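The numbers in the tables were computed with constants of no real substance.

The ratio of what is still unmade at two readings of one flask tells us more than the amount of X does, so we work with that ratio.

| setting | larch | maple | oak | ash | ochre | green | grey | red | blue |
|---|---|---|---|---|---|---|---|---|---|
| G | 0.026 M (in portions, 2) | 0.077 M (in portions, 2) | 0.15 M (in portions, 2) | 0.10 M (in portions, 2) | 0.20 M (in portions, 2) | 0.10 M (in portions, 2) | 0.025 M (in portions, 2) | 0.050 M (in portions, 2) | 0.10 M (in portions, 2) |
| J | 10 µM | 10 µM | 10 µM | 13 µM | 10 µM | 15 µM | 10 µM | 30 µM | 10 µM |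
| remark | run made earlier; portions every 4.0 h | run made earlier; portions every 4.0 h | run made earlier; portions every 4.0 h | run made earlier; portions every 4.0 h | the portions of G follow each other after 6.0 h, the first at the start | the portions of G follow each other after 1.0 h, the first at the start | the portions of G follow each other after 2.5 h, the first at the start | the portions of G follow each other after 12 h, the first at the start | the portions of G follow each other after 4.0 h, the first at the start |
| time |  |  |  |  | 8.0 h | 8.0 h | 8.0 h | 8.0 h | 8.0 h |

| run | time / h | X / % | G / % |
|---|---|---|---|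
| larch | 0.417 | 10.8 | 34.6 |
| larch | 0.833 | 16.9 | 27.8 |
| larch | 1.50 | 27.1 | 15.3 |
| larch | 3.00 | 37.6 | 6.7 |
| larch | 6.00 | 76.7 | 14.0 |
| maple | 0.417 | 8.2 | 36.8 |
| maple | 0.833 | 16.0 | 29.7 |
| maple | 1.50 | 24.9 | 18.6 |
| maple | 3.00 | 34.9 | 6.9 |
| maple | 6.00 | 71.4 | 16.0 |
| oak | 1.00 | 13.9 | 29.3 |
| oak | 2.50 | 29.1 | 12.2 |
| oak | 3.00 | 33.2 | 9.8 |
| oak | 5.00 | 51.8 | 37.5 |
| oak | 6.00 | 64.7 | 21.1 |
| ash | 1.00 | 22.4 | 24.9 |
| ash | 2.50 | 35.2 | 7.0 |
| ash | 3.00 | 40.1 | 5.0 |
| ash | 5.00 | 64.3 | 26.0 |
| ash | 6.00 | 77.5 | 11.7 |

(each reading ± 1 percentage point)

1. the flasks put in order of amount of X, in percent of the G charged, best first, at 8.0 h (ochre / green / grey / red / blue)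
2. the same order at 1.5 h (ochre / green / grey / red / blue)
3. the amount of X, in percent of the G charged of the flask you put first, at 8.0 h
4. the amount of X, in percent of the G charged of the flask you put last, at 8.0 h

- percentages count the whole charge, also what has not yet gone in

By the unmade fraction we mean the part of the G put in so far that has not yet become X, told as a share of the whole charge. If that part falls in proportion to itself, equal stretches of time divide it by equal ratios. Ash has the same charge of G as green and blue, so we read it first. Its first portion leaves 27.6% of the charge unmade at 1.00 h and 9.90% at 3.00 h. That gives 0.513 h⁻¹ as the logarithm of the ratio over the time between, our clearing constant. It is a pseudo-first-order constant, good for this portion and this J.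

After the second portion of ash the whole charge counts, and the readings at 5.00 h and 6.00 h give 0.462 h⁻¹. This is lower than the first value, though the readings carry their scatter, and the enzyme is plainly still working.

An enzyme turns over in proportion to its amount, so we scale the constant by J, and green with 15 µM gets 0.592 h⁻¹. Its first portion is down to 27.7% of the charge unmade at 1.0 h. The second portion raises that to 77.7%, and the remaining time brings it to 1.24% at 8.0 h. Our reckoning is therefore 98.8% of X in green, which we put first.

We take that as the high end, because at 6.00 h ash still holds 10.8% of its charge as neither G nor X, and we cannot tell how fast that part comes back. Red we put last, because its second portion comes at 12 h, later than the reading, so its X stays within the 50.0% that has gone in.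

The forecast gives green > grey > blue > ochre > red at 8.0 h and red > green > grey > blue > ochre at 1.5 h, with 86% first and 47% last, on the ground that “The enzyme route saturates”.

The flask gives green > grey > blue > ochre > red at 8.0 h and red > green > grey > blue > ochre at 1.5 h, with green at 92.3% and red at 48.9%.

    G + J ⇌ E (K = 16.0 M⁻¹, k = 2.20 × 10⁶ M⁻¹ h⁻¹)
    E → J + X (k = 4600 h⁻¹)
    G ⇌ D (K = 0.810, k = 0.160 h⁻¹)

Green thus lacks 7.70% against our 1.24%, and at 8.0 h its D holds 6.46% while its G holds 1.27%. The clearing constant, scaled to the 10 µM of blue, becomes 0.394 h⁻¹. That leaves 27.7% of the charge unmade at 1.5 h, out of the 50.0% that has gone in, so we reckon 22.3% of X in blue, and blue stands at 23.1%.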